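## The problem

Preacredinone A (12) is a benzophenone: a 2,6-dimethoxyphenyl ring (ring A) and a pentasubstituted benzene (ring B: C1 aroyl, C2 OH, C3 H, C4 Me, C5 OMe, C6 CH2OAc) share one ketone carbon. All four positions ortho to that carbonyl are occupied, so the two aryl–carbonyl bonds are the most congested in the molecule. The aroyl group also sits meta to the C5 methoxy group, where Friedel–Crafts chemistry would not place it. There is no stereocenter; the only stereochemical element on the way is the geometry of an alkene that is later cleaved, so the whole difficulty is regiocontrol around ring B. Three features limit the reagents: the primary benzylic acetate ortho to the ketone (lost to base, liable to ionise in acid, and as the free alcohol able to close onto the ketone as a cyclic hemiketal), the free phenol, and the electron-rich ring A, whose C3' and C5' are each ortho to one methoxy group and para to the other. The feature that opens a short route is the C5–C6–C1 edge of ring B: C6 carries a one-carbon arm, its neighbour C5 is blocked by methoxy, and its other neighbour C1 carries the aroyl group. That is the pattern a Catellani reaction writes onto a 2-iodoanisole, with C6 as the ipso carbon and C1 as the only free ortho C–H. The remaining oxygen at C2 is ortho to the ketone and para to the C5 methoxy group, and ring A has no C–H ortho to the carbonyl, so a carbonyl-directed C–H oxidation can address C2 without a competing site.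

## Retrosynthesis

**C2–O bond last.** The target 12 is cut first at the C2–O bond, which leads to acetate 10; the forward reaction passes through aryl trifluoroacetate 11, which hydrolyses on work-up. Carrying the C2 oxygen from the start was weighed and set aside. In the aryl iodide it would sit next to the one C–H that the key coupling must activate, and the ketone would then have to be formed with all four ortho substituents already present. Removing it keeps the key step on a 1,2,3-trisubstituted arene. The forward reaction has to oxidise one C–H beside two electron-rich rings and a benzylic acetate; it can rely on C2–H being the only C–H ortho to the carbonyl in the whole molecule.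

**Acetoxymethyl group from a vinyl group.** The acetate of 10 is cut to keto alcohol 9, and the CH2OH carbon of 9 is traced through aldehyde 8 to the aryl-bound alkene carbon of cinnamate 7; the bond formally cut is the C=C bond of 7. An alkene is preferred to a nitrile or ester handle at C6 because its cleavage arrives at the aldehyde oxidation level, where a mild borohydride is enough; the other handles would need hydride reagents that endanger the diaryl ketone. Precursor 7 differs from 10 only in the side arm. The forward sequence must cleave an electron-poor alkene without attacking ring A and reduce an aldehyde beside a ketone that is shielded by three ortho substituents.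

**The C1–carbonyl and C6–vinyl bonds in one operation.** Cinnamate 7 is cut at both bonds at once, giving iodide 3, acid chloride 5 and acrylate 6. The neighbouring cuts are weaker. A Friedel–Crafts acylation would enter para to the methoxy group, not meta. Addition of a ring B organometallic to a ring A carbonyl compound needs a 1,2,3,4-tetrasubstituted ring B halide that is itself a multistep target. The three-component cut reduces ring B to a 1,2,3-trisubstituted benzene and leaves ring A untouched in a stock-derived reagent. The forward reaction must acylate the single ortho C–H of 3 with a di-ortho-substituted acid chloride and then vinylate the ipso carbon; the site is fixed by the methoxy group that blocks the other ortho position.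

**Building blocks.** Iodide 3 is cut at the C–I bond to the catalogue aniline 1, through diazonium salt 2. The amino group marks the position between nothing and methoxy that electrophilic iodination of an arene without it would not favour, since the position para to methoxy would react first. Acid chloride 5 comes from acid 4 by exchange of OH for Cl. Both precursors are simple benzene derivatives, and both forward reactions are routine.

## Roads not taken

**Alternative 1:** Baeyer–Villiger cleavage of an anthraquinone. Here the CH2OAc carbon is read as a former quinone carbonyl, so both rings and every carbon come from the tricyclic anthraquinone A1 (4-benzyloxy-5-methoxy-2-methyl-9,10-dioxoanthracen-1-yl methanesulfonate). The cut is the bond between ring A and that carbonyl.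
- Forward key step: a strong peracid would add to the quinone carbonyl flanked by the mesylate, ring A would migrate to oxygen, and the central ring would expand to the seven-membered lactone A2.
- Merits: the route mirrors the likely biogenesis, needs no C–C bond formation at all, and has the C2 oxygen in place from the beginning. In that last respect it is better than the chosen plan, which must oxidise a C–H bond at the end.
- Weak points: A1 needs three peri oxygens carried as three different groups, which is a multistep differentiation problem before the key step. Quinone carbonyls are poor Baeyer–Villiger substrates. The outcome depends on a choice between two carbonyls and two migrating aryl groups, and peracids strong enough for the job also hydroxylate electron-rich arenes. After A2 the lactone carbonyl must be reduced to CH2OH beside the ketone, the ring A phenol methylated, the mesylate exchanged for a methyl ether, the acetate installed and the benzyl group removed.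
- Comparison: the chosen plan sets against it a six-step sequence from stock compounds and regiochemistry fixed by blocked positions rather than by migratory preference.

**Alternative 2:** Gold-catalysed furan–yne phenol synthesis with a phthalan as mask. Ring B is cut at C1–C6 and C4–C5 and is built from the furfuryl propargyl ether A3.
- Forward key step: (Ph3P)AuNTf2, a complex of monovalent gold, would isomerise A3 to the phthalan phenol A4, moving the furan oxygen to C5 and closing ring B and the dihydrofuran ring in one atom-economic event.
- Merits: the ring A–carbon bond is made earlier by a simple carbonyl addition, so no hindered acylation is needed, and the cycloisomerisation is a dependable reaction. On the safety of the key step this road is better than the chosen plan.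
- Weak points: A4 still lacks the C2 oxygen, so it inherits the same late C–H hydroxylation. It also needs O-methylation at C5 and an oxidative opening of the phthalan that must select the doubly benzylic C–H over the CH2 group and stop before a phthalide forms. The stereocenter of A4 is created only to be destroyed.
- Comparison: the sequence is longer by several steps. The chosen plan answers with a shorter route that sets the ketone and the one-carbon arm at their final or near-final oxidation levels directly.

**Alternative 3:** Formal (3+3) cyclisation onto a furanone. Ring B is cut at C3–C4 and C1–C6 into the bis(silyl enol ether) A5 of the corresponding aroylacetone and the furanone A6.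
- Forward key step: under TiCl4 the terminal carbon of A5 would add to the methyl-bearing enone carbon of A6, the central carbon would close onto the furanone carbonyl, and aromatisation with opening of the furanone would give the deacetyl compound A7 with the free CH2OH at C6; one selective acetylation would finish the synthesis.
- Merits: it is the most convergent of the four ideas. It forms the hindered aryl ketone before ring B exists and delivers the C2 hydroxyl without any late oxidation; in both respects it is better than the chosen plan.
- Weak points: A6 is not a stock compound. Its electrophilic carbon is fully substituted and deactivated by two oxygen donors. It can enolise toward a hydroxyfuran under the Lewis acid, and its use as a ring-opening 1,3-dielectrophile has no close model. The regiochemistry of the cyclisation rests on a subtle preference between two electrophilic sites.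
- Comparison: the chosen plan sets against this a key step of a known reaction class run on purchasable or one-step partners, with the site of reaction fixed by a blocked position.

Key step: step 3

## Route

Remark: keto alcohol 9 is written as the open hydroxy ketone, although it can equilibrate with its cyclic hemiketal; both forms lead to the same acetate 10.

Step 1
Reactants: 1 2-methoxy-3-methylaniline
Product: 3 1-iodo-2-methoxy-3-methylbenzene, via aryl diazonium chloride 2 (not isolated)
Conditions: NaNO2, aq. HCl, 0 °C; then KI, 0 °C → rt
Reagents that add atoms: potassium iodide, [K+].[I-]
Why: Diazotisation and iodide displacement (Sandmeyer-type iodination, which needs no copper) replace NH2 by I at the same carbon, so the 1,2,3-pattern of 1 is carried over unchanged.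

Step 2
Reactants: 4 2,6-dimethoxybenzoic acid
Product: 5 2,6-dimethoxybenzoyl chloride
Conditions: (COCl)2, cat. DMF, CH2Cl2, 0 °C → rt
Reagents that add atoms: oxalyl chloride, ClC(=O)C(Cl)=O
Why: Standard acid chloride formation through the Vilsmeier-type chloroiminium species; the methyl ethers are untouched, and freshly made 5 free of acid and anhydride is wanted for step 3.

Step 3
Reactants: 3 1-iodo-2-methoxy-3-methylbenzene; 5 2,6-dimethoxybenzoyl chloride; 6 methyl acrylate
Product: 7 methyl (E)-3-[6-(2,6-dimethoxybenzoyl)-2-methoxy-3-methylphenyl]prop-2-enoate
Conditions: Pd(OAc)2 (10 mol %), P(2-furyl)3 (25 mol %), norbornene, Cs2CO3, toluene, 100 °C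
Reagents that add atoms: none
Why: Catellani three-component coupling (ortho C–H acylation with ipso Heck termination), a reaction type known for ortho-substituted aryl iodides, aroyl chlorides and acrylates. Zerovalent palladium inserts into the C–I bond of 3, the strained norbornene inserts into the aryl–palladium bond, and base-assisted palladation of the single ortho C–H (future C1) gives the five-membered aryl–norbornyl palladacycle of divalent palladium. Acid chloride 5 adds oxidatively to give an acyl complex of tetravalent palladium, and aryl–acyl reductive elimination forms the C1–carbonyl bond. The arene is now substituted at both ortho positions, which drives norbornene out by β-carbon elimination; the resulting arylpalladium species inserts acrylate 6 and loses a β-hydride in a syn sense, forming the C6–vinyl bond and fixing the E geometry. No ring of the product is closed and no stereocenter is formed; the palladacycle is a transient only. Site selectivity comes from the substrate: the methoxy group occupies one ortho position, so only one C–H can be acylated and no second ortho functionalisation can follow. The step needs acylation of the palladacycle to outrun its decay and any direct Heck coupling of the first arylpalladium species, so the most electrophilic acyl donor is used in excess, norbornene is kept in excess over the acrylate, and the electron-poor phosphine is chosen to ease the high-valent steps.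

Step 4
Reactants: 7 methyl (E)-3-[6-(2,6-dimethoxybenzoyl)-2-methoxy-3-methylphenyl]prop-2-enoate
Product: 9 (2,6-dimethoxyphenyl)[2-(hydroxymethyl)-3-methoxy-4-methylphenyl]methanone, via aroylbenzaldehyde 8 (not isolated)
Conditions: O3, CH2Cl2/MeOH, −78 °C; then NaBH4, −78 → 0 °C
Reagents that add atoms: ozone, [O-][O+]=O
Why: Ozonolysis with reductive borohydride work-up cleaves the C=C bond and reduces the peroxidic intermediates and aldehyde 8 in the same flask; ozone is stopped at the first sign of excess because ring A is electron-rich. The diaryl ketone is shielded by three ortho substituents and by reversible hemiketal formation with the new alkoxide, so NaBH4 at or below 0 °C should leave it alone.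

Step 5
Reactants: 9 (2,6-dimethoxyphenyl)[2-(hydroxymethyl)-3-methoxy-4-methylphenyl]methanone
Product: 10 [6-(2,6-dimethoxybenzoyl)-2-methoxy-3-methylphenyl]methyl acetate
Conditions: Ac2O, pyridine, DMAP (cat.), CH2Cl2, 0 °C → rt
Reagents that add atoms: acetic anhydride, CC(=O)OC(C)=O
Why: DMAP-catalysed O-acetylation of the primary benzylic alcohol; any hemiketal form of 9 is in equilibrium with the open hydroxy ketone and only the primary alcohol is acylated at a useful rate, so the material funnels to 10 under non-acidic conditions.

Step 6
Reactants: 10 [6-(2,6-dimethoxybenzoyl)-2-methoxy-3-methylphenyl]methyl acetate
Product: 12 preacredinone A, [2-(2,6-dimethoxybenzoyl)-3-hydroxy-6-methoxy-5-methylphenyl]methyl acetate, via aryl trifluoroacetate 11 (not isolated)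
Conditions: Pd(O2CCF3)2 (10 mol %), PhI(O2CCF3)2, ClCH2CH2Cl, 80 °C; then aqueous work-up
Reagents that add atoms: [bis(trifluoroacetoxy)iodo]benzene, O=C(OI(OC(=O)C(F)(F)F)c1ccccc1)C(F)(F)F
Why: Palladium-catalysed ketone-directed ortho C–H hydroxylation of a diaryl ketone: carbonyl-assisted palladation by electrophilic divalent palladium, oxidation by the trivalent iodine reagent, C–O reductive elimination to 11, and hydrolysis of the labile aryl trifluoroacetate on work-up. C2–H is the only C–H ortho to the carbonyl on either ring and lies para to the C5 methoxy group, so chelation and electronics point to the same carbon. A non-acidic chlorinated solvent is used in place of a carboxylic acid medium to spare the benzylic acetate, and the product phenol is protected from further oxidation by its hydrogen bond to the ketone.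

## Compound list

1 | 2-methoxy-3-methylaniline | COc1c(C)cccc1N | starting material
2 | 2-methoxy-3-methylbenzenediazonium chloride | COc1c(C)cccc1[N+]#N.[Cl-] | intermediate (not isolated)
3 | 1-iodo-2-methoxy-3-methylbenzene | COc1c(C)cccc1I | intermediate
4 | 2,6-dimethoxybenzoic acid | COc1cccc(OC)c1C(O)=O | starting material
5 | 2,6-dimethoxybenzoyl chloride | COc1cccc(OC)c1C(Cl)=O | intermediate
6 | methyl acrylate | C=CC(=O)OC | starting material
7 | methyl (E)-3-[6-(2,6-dimethoxybenzoyl)-2-methoxy-3-methylphenyl]prop-2-enoate | COC(=O)/C=C/c1c(OC)c(C)ccc1C(=O)c1c(OC)cccc1OC | intermediate
8 | 6-(2,6-dimethoxybenzoyl)-2-methoxy-3-methylbenzaldehyde | O=Cc1c(OC)c(C)ccc1C(=O)c1c(OC)cccc1OC | intermediate (not isolated)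
9 | (2,6-dimethoxyphenyl)[2-(hydroxymethyl)-3-methoxy-4-methylphenyl]methanone | COc1cccc(OC)c1C(=O)c1ccc(C)c(OC)c1CO | intermediate
10 | [6-(2,6-dimethoxybenzoyl)-2-methoxy-3-methylphenyl]methyl acetate | COc1cccc(OC)c1C(=O)c1ccc(C)c(OC)c1COC(C)=O | intermediate
11 | [2-(2,6-dimethoxybenzoyl)-6-methoxy-5-methyl-3-(trifluoroacetoxy)phenyl]methyl acetate | COc1cccc(OC)c1C(=O)c1c(OC(=O)C(F)(F)F)cc(C)c(OC)c1COC(C)=O | intermediate (not isolated)
12 | preacredinone A, [2-(2,6-dimethoxybenzoyl)-3-hydroxy-6-methoxy-5-methylphenyl]methyl acetate | COc1cccc(OC)c1C(=O)c1c(O)cc(C)c(OC)c1COC(C)=O | target

## Step count and risk

Total step count: 6. Longest linear sequence: 5 steps (steps 1, 3, 4, 5 and 6, from aniline 1).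

**Step 3 (key step).**
- Risk: acylation of the palladacycle by the di-ortho-substituted acid chloride may be too slow. The catalyst would then be diverted into premature Heck coupling of the first arylpalladium species, into reductive collapse of the palladacycle onto the norbornane unit, or into base-mediated consumption of the acid chloride.
- Fallback: this replaces palladium catalysis by directed ortho-lithiation. It sets out from iodide 3 (together with acid chloride 5) and comes back to the route at keto alcohol 9.
  - Iodine–magnesium exchange with iPrMgCl·LiCl would give (2-methoxy-3-methylphenyl)magnesium chloride F1, and formylation with DMF would give 2-methoxy-3-methylbenzaldehyde F2.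
  - Addition of LiN(Me)CH2CH2NMe2 would mask the aldehyde in the flask as the lithium α-amino alkoxide F3. Its chelating side arm would direct n-BuLi to the only ortho C–H (future C1) to give the ring-lithiated species F4.
  - Acylation with an excess of 5 would give the acylated amino alkoxide F5. Aqueous acid work-up would release aldehyde 8, here isolated, and NaBH4 would reduce it to 9.
  - This path forms the C1–carbonyl bond by polar chemistry and needs no alkene cleavage, at the price of giving up the three-component coupling.

**Step 6.**
- Risk: the trivalent iodine oxidant may attack electron-rich ring A; the trifluoroacetic acid released may ionise the benzylic acetate; and the crowded carbonyl may turn out of the plane of ring B, which would slow cyclopalladation.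
- Fallback: this forms a C–B bond under neutral, non-oxidising conditions and oxidises it afterwards. It sets out from acetate 10 and comes back at target 12. Ketone-directed ortho C–H borylation with B2pin2 under [Ir(OMe)(cod)]2 and AsPh3 in a hydrocarbon solvent would give the arylboronate [2-(2,6-dimethoxybenzoyl)-6-methoxy-5-methyl-3-(4,4,5,5-tetramethyl-1,3,2-dioxaborolan-2-yl)phenyl]methyl acetate F6. Oxidation of the C–B bond with Me3NO at room temperature would give 12 without acid, base or an arene-oxidising reagent.

**Step 4.**
- Risk: ozone may oxidise ring A once the alkene is consumed, or excess borohydride may reduce the diaryl ketone.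
- Fallback: this replaces ozone by osmium-mediated dihydroxylation and glycol cleavage. It sets out from cinnamate 7 and comes back at keto alcohol 9. Upjohn dihydroxylation (K2OsO4·2H2O, N-methylmorpholine N-oxide) would give the racemic syn diol methyl (2R*,3S*)-3-[6-(2,6-dimethoxybenzoyl)-2-methoxy-3-methylphenyl]-2,3-dihydroxypropanoate F7. NaIO4 would cleave it to aldehyde 8, here isolated, and one equivalent of NaBH4 at 0 °C would give 9.

## Further compounds

F1 | step 3 | (2-methoxy-3-methylphenyl)magnesium chloride | COc1c(C)cccc1[Mg]Cl
F2 | step 3 | 2-methoxy-3-methylbenzaldehyde | COc1c(C)cccc1C=O
F3 | step 3 | lithium {[2-(dimethylamino)ethyl](methyl)amino}(2-methoxy-3-methylphenyl)methanolate (racemic) | COc1c(C)cccc1C([O-])N(C)CCN(C)C.[Li+]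
F4 | step 3 | lithium {[2-(dimethylamino)ethyl](methyl)amino}(6-lithio-2-methoxy-3-methylphenyl)methanolate (racemic) | [Li]c1ccc(C)c(OC)c1C([O-])N(C)CCN(C)C.[Li+]
F5 | step 3 | lithium [6-(2,6-dimethoxybenzoyl)-2-methoxy-3-methylphenyl]{[2-(dimethylamino)ethyl](methyl)amino}methanolate (racemic) | COc1cccc(OC)c1C(=O)c1ccc(C)c(OC)c1C([O-])N(C)CCN(C)C.[Li+]
F6 | step 6 | [2-(2,6-dimethoxybenzoyl)-6-methoxy-5-methyl-3-(4,4,5,5-tetramethyl-1,3,2-dioxaborolan-2-yl)phenyl]methyl acetate | COc1cccc(OC)c1C(=O)c1c(B2OC(C)(C)C(C)(C)O2)cc(C)c(OC)c1COC(C)=O
F7 | step 4 | methyl (2R*,3S*)-3-[6-(2,6-dimethoxybenzoyl)-2-methoxy-3-methylphenyl]-2,3-dihydroxypropanoate (racemic; one enantiomer drawn) | COC(=O)[C@@H](O)[C@H](O)c1c(OC)c(C)ccc1C(=O)c1c(OC)cccc1OC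
A1 | alternative 1 | 4-(benzyloxy)-5-methoxy-2-methyl-9,10-dioxo-9,10-dihydroanthracen-1-yl methanesulfonate | COc1cccc2C(=O)c3c(OS(C)(=O)=O)c(C)cc(OCc4ccccc4)c3C(=O)c12
A2 | alternative 1 | 10-(benzyloxy)-1-methoxy-8-methyl-7-(methylsulfonyloxy)dibenzo[b,e]oxepine-6,11-dione | COc1cccc2OC(=O)c3c(OS(C)(=O)=O)c(C)cc(OCc4ccccc4)c3C(=O)c12
A3 | alternative 2 | 2-[(2,6-dimethoxyphenyl)(prop-2-yn-1-yloxy)methyl]-5-methylfuran (racemic) | COc1cccc(OC)c1C(OCC#C)c1ccc(C)o1
A4 | alternative 2 | 1-(2,6-dimethoxyphenyl)-5-methyl-1,3-dihydroisobenzofuran-4-ol (racemic) | COc1cccc(OC)c1C1OCc2c(O)c(C)ccc12
A5 | alternative 3 | (Z)-1-(2,6-dimethoxyphenyl)-1,3-bis(trimethylsilyloxy)buta-1,3-diene | COc1cccc(OC)c1/C(O[Si](C)(C)C)=C/C(O[Si](C)(C)C)=C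
A6 | alternative 3 | 4-methoxy-5-methylfuran-3(2H)-one | COC1=C(C)OCC1=O
A7 | alternative 3 | (2,6-dimethoxyphenyl)[6-hydroxy-2-(hydroxymethyl)-3-methoxy-4-methylphenyl]methanone | COc1cccc(OC)c1C(=O)c1c(O)cc(C)c(OC)c1CO
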